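**Assumption:** Birch methylation of the (S)-2-(methoxymethyl)pyrrolidine benzamide is taken to give the (1R) quaternary centre drawn in 7; if the sense is opposite, the (R)-amine is used.

Positions are given in briarane numbering: C1 quaternary carbon, C2–C10 ten-membered ring, C11–C14 rest of ring A, C16/C20 exocyclic methylenes, C17–C19 lactone. Target: 1R,2S,3E,6S,7R,8R,9S,10S,14S,17R. The chlorovinyl group of 14–27 is carried as an E/Z mixture, which converges in step 16.

## Retrosynthetic overview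

1. Target 29 ⇒ acyclic aldehyde ester 26: one CrCl2 operation forms C6–C7 (ten-membered ring, C6–Cl, C5 methylene) and the γ-lactone together, last.
2. 26 ⇒ ketone 22 + methyl 2-bromopropanoate (Reformatsky, C8–C17); 22 ⇒ allylsilane 18 + 3,3-dimethoxy-2-oxopropanal (Hosomi–Sakurai, C9–C10, C11 methylene).
3. 18 ⇒ ring-A aldehyde 10 + chloroenyne 14 (alkenylzinc addition, C2–C3, 3E).
4. 10 ⇒ benzamide 5: ring A comes first, from an arene by asymmetric Birch reduction–methylation (C1), then the ten-membered ring and lactone close in the same step.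

## Route

Step 1
Reactants: 1 5-bromo-2-methoxybenzoic acid; 2 (S)-2-(methoxymethyl)pyrrolidine
Product: 4 bromo benzamide of the prolinol methyl ether, via acid chloride 3 (not isolated)
Conditions: (COCl)2, DMF (cat.), CH2Cl2, 0 → 23 °C; then 2, Et3N, CH2Cl2, 0 °C
Reagents that add atoms: none
Why: Acid chloride amidation; no new stereocentre, the amide is the chiral auxiliary for step 3.

Step 2
Reactants: 4 bromo benzamide
Product: 5 benzylsilane benzamide
Conditions: Me3SiCH2MgCl, Pd(PPh3)4 (3 mol %), THF, 60 °C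
Reagents that add atoms: (trimethylsilyl)methylmagnesium chloride, C[Si](C)(C)C[Mg]Cl
Why: Kumada–Corriu coupling at zerovalent palladium installs the benzylic silane that becomes the allylsilane and later the C11 methylene; the hindered tertiary amide resists the Grignard reagent.

Step 3
Reactants: 5 benzylsilane benzamide
Product: 7 (1R)-2-methoxy-1-methyl-5-(trimethylsilylmethyl)cyclohexa-2,5-diene-1-carboxamide, via potassium amide enolate 6 (not isolated)
Conditions: K, NH3(l)–THF, t-BuOH (1 equiv), −78 °C; then MeI, −78 °C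
Reagents that add atoms: iodomethane, CI
Why: Schultz asymmetric Birch reduction–alkylation: the chelated amide enolate is methylated on the face remote from the pyrrolidine ring, setting the C1 quaternary centre, and the benzylsilane emerges as the C10=C11 allylsilane.

Step 4
Reactants: 7 dienyl methyl enol ether
Product: 8 β-keto amide (C14 ketone)
Conditions: 1 M HCl, THF, 0 °C, 30 min
Reagents that add atoms: water, O
Why: Enol ether hydrolysis; the alkene cannot conjugate because C1 is quaternary, and the allylsilane survives cold dilute acid.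

Step 5
Reactants: 8 β-keto amide
Product: 9 β-hydroxy amide (14S)
Conditions: LiBH(s-Bu)3, THF, −78 °C; then H2O
Reagents that add atoms: none
Why: Bulky-hydride ketone reduction: equatorial attack anti to the carboxamide gives the axial C14 alcohol trans to the C1 methyl; the amide is inert.

Step 6
Reactants: 9 β-hydroxy amide
Product: 10 (1R,6S)-6-hydroxy-1-methyl-3-(trimethylsilylmethyl)cyclohex-2-ene-1-carbaldehyde
Conditions: Cp2Zr(H)Cl (2.5 equiv), THF, 23 °C; then H2O, SiO2
Reagents that add atoms: water, O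
Why: Cp2Zr(H)Cl reduction of a tertiary amide (hydrozirconation of C=O, iminium, hydrolysis) stops at the aldehyde and releases the auxiliary; the trisubstituted alkene is too hindered to hydrozirconate.

Step 7
Reactants: 11 1,3-dichloropropan-2-one; 12 ethynylmagnesium bromide
Product: 13 1-chloro-2-(chloromethyl)but-3-yn-2-ol
Conditions: THF, −78 °C; then pH 7 buffer, −78 °C
Reagents that add atoms: none
Why: Grignard 1,2-addition to a very electrophilic ketone, quenched cold before the chlorohydrin alkoxide can close to an epoxide.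

Step 8
Reactants: 13 propargylic alcohol
Product: 14 1-chloro-2-(chloromethyl)but-1-en-3-yne (E/Z mixture)
Conditions: Burgess reagent (Et3N+SO2N−CO2Me), benzene, 50 °C
Reagents that add atoms: none
Why: Burgess syn-elimination under non-basic conditions (no epoxide formation) toward either equivalent CH2Cl arm.

Step 9
Reactants: 10 ring-A hydroxy aldehyde; 14 chloroenyne
Product: 17 ring-A 1,3-diol carrying the chlorodienyl chain (2S), via alkenylzirconocene 15 (not isolated), via alkenylzinc 16 (not isolated)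
Conditions: 14, Cp2Zr(H)Cl, CH2Cl2, 23 °C; Me2Zn, toluene, −65 °C; then 10, 0 °C; H2O
Reagents that add atoms: none
Why: Hydrozirconation–zinc transmetallation and 1,2-addition (Wipf protocol): syn-hydrozirconation fixes the 3E alkene, and the zinc alkoxide of the C14 hydroxyl chelates the aldehyde so that attack anti to the axial C10 arm of the chelate gives the 1,3-anti diol.

Step 10
Reactants: 17 diol
Product: 18 C2,C14-diacetate allylsilane
Conditions: Ac2O, Et3N, DMAP (cat.), CH2Cl2, 23 °C
Reagents that add atoms: acetic anhydride, CC(=O)OC(C)=O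
Why: DMAP-catalysed acylation installs two of the three final acetates.

Step 11
Reactants: 19 1,1-dimethoxypropan-2-one
Product: 20 3,3-dimethoxy-2-oxopropanal
Conditions: SeO2, 1,4-dioxane, H2O (cat.), 90 °C; distilled and used anhydrous
Reagents that add atoms: selenium dioxide, O=[Se]=O
Why: Riley oxidation of the methyl ketone to the glyoxal; the acetal CH does not enolise under these conditions.

Step 12
Reactants: 18 allylsilane diacetate; 20 keto aldehyde (2 equiv)
Product: 21 α-hydroxy ketone with C11 exocyclic methylene (9S,10S)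
Conditions: BF3·OEt2, CH2Cl2, −78 °C; aq. NaHCO3
Reagents that add atoms: none
Why: Hosomi–Sakurai allylation: anti-SE2' attack on the activated aldehyde through an open antiperiplanar transition state gives the syn C9/C10 pair, the electrophile entering C10 anti to the larger C1 substituent (the C2 chain), and loss of silicon creates the C11 methylene.

Step 13
Reactants: 21 α-hydroxy ketone
Product: 22 α-acetoxy ketone (triacetate)
Conditions: Ac2O, pyridine, DMAP (cat.), CH2Cl2, 0 °C
Reagents that add atoms: acetic anhydride, CC(=O)OC(C)=O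
Why: Acylation traps the α-ketol before C9 can epimerise and installs the third final acetate.

Step 14
Reactants: 22 α-acetoxy ketone; 23 methyl 2-bromopropanoate
Product: 25 β-hydroxy ester with C8 carbinol (8R,17R), via bromozinc enolate 24 (not isolated)
Conditions: 23, Zn (Me3SiCl-activated), THF, 40 °C, solution decanted from Zn; then 22, THF, −20 → 0 °C; H2O
Reagents that add atoms: none
Why: Reformatsky reaction: the weakly basic zinc enolate adds to the doubly α-oxygenated ketone under polar Felkin–Anh control by the non-chelating C9 acetate (sets C8), and a closed Zimmerman–Traxler transition state with the C9 arm equatorial is expected to favour 17R.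

Step 15
Reactants: 25 dimethyl acetal
Product: 26 α-hydroxy aldehyde ester
Conditions: CF3CO2H–H2O (4:1), CH2Cl2, 0 °C; used at once
Reagents that add atoms: water, O
Why: Acetal hydrolysis frees the C7 aldehyde; C8 is quaternary, so the α-hydroxy aldehyde cannot enolise.

Step 16
Reactants: 26 α-hydroxy aldehyde ester
Product: 29 CNP0178742.3, via allylchromium 27 (not isolated), via hydroxy ester 28 (not isolated)
Conditions: CrCl2 (6 equiv), LiI (cat.), THF–DMF (3:1), 0.003 M, slow addition, 23 °C; then 10% aq. citric acid, 23 °C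
Reagents that add atoms: none
Why: Proposed new method: divalent chromium inserts into the primary allylic chloride and the γ-chloroallylchromium adds through its chlorine-bearing carbon to the aldehyde in a chair transition state (closest known reactions: Nozaki–Hiyama–Kishi allylation macrocyclisation and intermolecular chromium-mediated addition of 1,3-dichloropropene to aldehydes), closing the ten-membered ring, setting the anti C6–Cl/C7–O pair from either chloroalkene isomer and creating the C5 methylene; the trivalent-chromium chelate of the C8 alkoxide and aldehyde is expected to direct attack so that C6 ends trans to C9, and the C7 alkoxide then acylates the γ-ester to close the lactone.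

## Compound list

1 | 5-bromo-2-methoxybenzoic acid | COc1ccc(Br)cc1C(=O)O | starting material
2 | (S)-2-(methoxymethyl)pyrrolidine | COC[C@@H]1CCCN1 | starting material
3 | 5-bromo-2-methoxybenzoyl chloride | COc1ccc(Br)cc1C(Cl)=O | intermediate
4 | (5-bromo-2-methoxyphenyl)[(2S)-2-(methoxymethyl)pyrrolidin-1-yl]methanone | COC[C@@H]1CCCN1C(=O)c1cc(Br)ccc1OC | intermediate
5 | {2-methoxy-5-[(trimethylsilyl)methyl]phenyl}[(2S)-2-(methoxymethyl)pyrrolidin-1-yl]methanone | COC[C@@H]1CCCN1C(=O)c1cc(C[Si](C)(C)C)ccc1OC | intermediate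
6 | potassium amide enolate of 1,4-dihydro-5 | COC[C@@H]1CCCN1C([O-])=C1C=C(C[Si](C)(C)C)CC=C1OC.[K+] | intermediate
7 | [(1R)-2-methoxy-1-methyl-5-[(trimethylsilyl)methyl]cyclohexa-2,5-dien-1-yl][(2S)-2-(methoxymethyl)pyrrolidin-1-yl]methanone | COC[C@@H]1CCCN1C(=O)[C@]1(C)C=C(C[Si](C)(C)C)CC=C1OC | intermediate
8 | (2R)-2-{[(2S)-2-(methoxymethyl)pyrrolidin-1-yl]carbonyl}-2-methyl-4-[(trimethylsilyl)methyl]cyclohex-3-en-1-one | COC[C@@H]1CCCN1C(=O)[C@]1(C)C=C(C[Si](C)(C)C)CCC1=O | intermediate
9 | (1S,2R)-2-{[(2S)-2-(methoxymethyl)pyrrolidin-1-yl]carbonyl}-2-methyl-4-[(trimethylsilyl)methyl]cyclohex-3-en-1-ol | COC[C@@H]1CCCN1C(=O)[C@]1(C)C=C(C[Si](C)(C)C)CC[C@@H]1O | intermediate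
10 | (1R,6S)-6-hydroxy-1-methyl-3-[(trimethylsilyl)methyl]cyclohex-2-ene-1-carbaldehyde | O=C[C@]1(C)C=C(C[Si](C)(C)C)CC[C@@H]1O | intermediate
11 | 1,3-dichloropropan-2-one | ClCC(=O)CCl | starting material
12 | ethynylmagnesium bromide | C#C[Mg]Br | starting material
13 | 1-chloro-2-(chloromethyl)but-3-yn-2-ol | OC(CCl)(CCl)C#C | intermediate
14 | 1-chloro-2-(chloromethyl)but-1-en-3-yne (E/Z mixture) | ClC=C(CCl)C#C | intermediate
15 | chloro[(1E)-4-chloro-3-(chloromethyl)buta-1,3-dien-1-yl]zirconocene | ClC=C(CCl)/C=C/[Zr](Cl)(C1C=CC=C1)C1C=CC=C1 | intermediate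
16 | [(1E)-4-chloro-3-(chloromethyl)buta-1,3-dien-1-yl](methyl)zinc | ClC=C(CCl)/C=C/[Zn]C | intermediate
17 | (1S,2R)-2-[(1S,2E)-5-chloro-4-(chloromethyl)-1-hydroxypenta-2,4-dien-1-yl]-2-methyl-4-[(trimethylsilyl)methyl]cyclohex-3-en-1-ol | ClCC(=CCl)/C=C/[C@H](O)[C@]1(C)C=C(C[Si](C)(C)C)CC[C@@H]1O | intermediate
18 | (1S,2R)-2-[(1S,2E)-1-acetoxy-5-chloro-4-(chloromethyl)penta-2,4-dien-1-yl]-2-methyl-4-[(trimethylsilyl)methyl]cyclohex-3-en-1-yl acetate | ClCC(=CCl)/C=C/[C@H](OC(C)=O)[C@]1(C)C=C(C[Si](C)(C)C)CC[C@@H]1OC(C)=O | intermediate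
19 | 1,1-dimethoxypropan-2-one | COC(OC)C(C)=O | starting material
20 | 3,3-dimethoxy-2-oxopropanal | COC(OC)C(=O)C=O | intermediate
21 | (1S,2R,3S)-2-[(1S,2E)-1-acetoxy-5-chloro-4-(chloromethyl)penta-2,4-dien-1-yl]-3-[(1S)-1-hydroxy-3,3-dimethoxy-2-oxopropyl]-2-methyl-4-methylidenecyclohexyl acetate | C=C1CC[C@H](OC(C)=O)[C@](C)([C@@H](OC(C)=O)/C=C/C(=CCl)CCl)[C@H]1[C@H](O)C(=O)C(OC)OC | intermediate
22 | (1S,2R,3S)-2-[(1S,2E)-1-acetoxy-5-chloro-4-(chloromethyl)penta-2,4-dien-1-yl]-3-[(1S)-1-acetoxy-3,3-dimethoxy-2-oxopropyl]-2-methyl-4-methylidenecyclohexyl acetate | C=C1CC[C@H](OC(C)=O)[C@](C)([C@@H](OC(C)=O)/C=C/C(=CCl)CCl)[C@H]1[C@H](OC(C)=O)C(=O)C(OC)OC | intermediate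
23 | methyl 2-bromopropanoate (racemic) | COC(=O)C(C)Br | starting material
24 | bromozinc enolate BrZnCH(CH3)CO2CH3 | COC(=O)C(C)[Zn]Br | intermediate
25 | methyl (2R,3R,4S)-4-acetoxy-4-{(1S,2R,3S)-3-acetoxy-2-[(1S,2E)-1-acetoxy-5-chloro-4-(chloromethyl)penta-2,4-dien-1-yl]-2-methyl-6-methylidenecyclohexyl}-3-(dimethoxymethyl)-3-hydroxy-2-methylbutanoate | C=C1CC[C@H](OC(C)=O)[C@](C)([C@@H](OC(C)=O)/C=C/C(=CCl)CCl)[C@H]1[C@H](OC(C)=O)[C@@](O)(C(OC)OC)[C@@H](C)C(=O)OC | intermediate
26 | methyl (2R,3R,4S)-4-acetoxy-4-{same cyclohexyl group as in 25}-3-formyl-3-hydroxy-2-methylbutanoate | C=C1CC[C@H](OC(C)=O)[C@](C)([C@@H](OC(C)=O)/C=C/C(=CCl)CCl)[C@H]1[C@H](OC(C)=O)[C@@](O)(C=O)[C@@H](C)C(=O)OC | intermediate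
27 | allylchromium dichloride from 26 (Cr on C16) | C=C1CC[C@H](OC(C)=O)[C@](C)([C@@H](OC(C)=O)/C=C/C(=CCl)C[Cr](Cl)Cl)[C@H]1[C@H](OC(C)=O)[C@@](O)(C=O)[C@@H](C)C(=O)OC | intermediate
28 | macrocyclic 7,8-dihydroxy methyl ester (seco-lactone of 29; 6S,7R) | C=C1CC[C@H](OC(C)=O)[C@]2(C)[C@@H](OC(C)=O)/C=C/C(=C)[C@H](Cl)[C@H](O)[C@@](O)([C@@H](C)C(=O)OC)[C@@H](OC(C)=O)[C@@H]12 | intermediate
29 | CNP0178742.3 (2,9,14-triacetoxy-6-chloro-8-hydroxy briarane 7,19-lactone) | C=C1CC[C@H](OC(C)=O)[C@]2(C)[C@@H](OC(C)=O)/C=C/C(=C)[C@H](Cl)[C@@H]3OC(=O)[C@H](C)[C@@]3(O)[C@@H](OC(C)=O)[C@@H]12 | target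

## Step count and risks

Total steps: 16. Longest linear sequence: 13 (steps 1–6, 9, 10, 12–16).

**Step 16 (key cyclisation).** Risks are oligomerisation, the wrong face at C7 (cis-fused lactone), α-ketol rearrangement of 26 and reduction of the product's allylic chloride by excess CrCl2. Fallback: set out from acetal 25 and return at 28. Borylation of the primary allylic chloride (B2pin2, Pd2(dba)3, DMSO, 40 °C) through the syn π-allyl complex gives the (E)-γ-chloroallyl pinacol boronate F1. Acetal hydrolysis as in step 15 gives aldehyde boronate F2, which closes the ring by a metal-free allylboration through a closed chair (E-boronate gives the anti chlorohydrin). Aqueous work-up gives hydroxy ester 28, and PPTS closes the lactone to 29.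

**Step 12 (Hosomi–Sakurai union).** The C10 face is not secured: the axial C1 methyl may direct the electrophile to the wrong side, and syn/anti control at C9 rests on an open transition state. Fallback: set out from 18 and return at 22, setting C10 thermodynamically and C9 by reduction. HC(OMe)3 with Me3SiOTf gives dimethyl acetal F3. Aqueous acid gives aldehyde F4, which DBU equilibrates to the isomer with the C2 and C9 arms trans-diequatorial. 2-Lithio-2-(dimethoxymethyl)-1,3-dithiane at −78 °C gives carbinol F5 as C9 epimers. Dess–Martin oxidation gives ketone F6, and Felkin–Anh reduction with LiBH(s-Bu)3 returns F5 as the 9S epimer. Acetylation gives acetate F7, and PhI(OCOCF3)2 in wet MeCN unmasks the ketone to give 22.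

**Step 14 (Reformatsky).** Zinc chelation by the acetate would invert C8, C17 selectivity is likely to be modest, and acetate migration in the zinc alkoxide is possible. Fallback: set out from 22 and return at 29 with an auxiliary-controlled aldol. The chlorotitanium enolate of 4-benzyl-3-propanoyl-1,3-oxazolidin-2-one (in the antipode that leads to 17R; TiCl4, i-Pr2NEt, −78 °C) adds to 22 to give imide aldol adduct F8 with reagent-controlled C17. Acetal hydrolysis gives aldehyde imide F9. The CrCl2 cyclisation of step 16 then gives 29 directly, the C7 alkoxide expelling the oxazolidinone.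

Further compounds
F1 | step 16 | (E)-γ-chloroallyl pinacol boronate of 25 (Bpin in place of the primary chloride) | C=C1CC[C@H](OC(C)=O)[C@](C)([C@@H](OC(C)=O)/C=C/C(=C\Cl)CB2OC(C)(C)C(C)(C)O2)[C@H]1[C@H](OC(C)=O)[C@@](O)(C(OC)OC)[C@@H](C)C(=O)OC
F2 | step 16 | aldehyde boronate (F1 with the acetal hydrolysed) | C=C1CC[C@H](OC(C)=O)[C@](C)([C@@H](OC(C)=O)/C=C/C(=C\Cl)CB2OC(C)(C)C(C)(C)O2)[C@H]1[C@H](OC(C)=O)[C@@](O)(C=O)[C@@H](C)C(=O)OC
F3 | step 12 | C10 dimethoxymethyl compound from 18 (C10 epimers) | C=C1CC[C@H](OC(C)=O)[C@](C)([C@@H](OC(C)=O)/C=C/C(=CCl)CCl)C1C(OC)OC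
F4 | step 12 | C10 carbaldehyde (trans-diequatorial isomer) | C=C1CC[C@H](OC(C)=O)[C@](C)([C@@H](OC(C)=O)/C=C/C(=CCl)CCl)[C@H]1C=O
F5 | step 12 | (9S)-carbinol bearing the 2-(dimethoxymethyl)-1,3-dithian-2-yl group | C=C1CC[C@H](OC(C)=O)[C@](C)([C@@H](OC(C)=O)/C=C/C(=CCl)CCl)[C@H]1[C@H](O)C2(C(OC)OC)SCCCS2
F6 | step 12 | C9 ketone (acyl dithiane) | C=C1CC[C@H](OC(C)=O)[C@](C)([C@@H](OC(C)=O)/C=C/C(=CCl)CCl)[C@H]1C(=O)C2(C(OC)OC)SCCCS2
F7 | step 12 | (9S)-acetate of F5 | C=C1CC[C@H](OC(C)=O)[C@](C)([C@@H](OC(C)=O)/C=C/C(=CCl)CCl)[C@H]1[C@H](OC(C)=O)C2(C(OC)OC)SCCCS2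
F8 | step 14 | imide aldol adduct (oxazolidinone analogue of 25; auxiliary stereocentre left unspecified in the SMILES of F8 and F9) | C=C1CC[C@H](OC(C)=O)[C@](C)([C@@H](OC(C)=O)/C=C/C(=CCl)CCl)[C@H]1[C@H](OC(C)=O)[C@@](O)(C(OC)OC)[C@@H](C)C(=O)N2C(Cc3ccccc3)COC2=O
F9 | step 14 | aldehyde imide (oxazolidinone analogue of 26) | C=C1CC[C@H](OC(C)=O)[C@](C)([C@@H](OC(C)=O)/C=C/C(=CCl)CCl)[C@H]1[C@H](OC(C)=O)[C@@](O)(C=O)[C@@H](C)C(=O)N2C(Cc3ccccc3)COC2=O
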